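Readings and results were generated by integration from invented constants.

At 80.0 s, the last reading of the autumn flask, the two products together stand at 9.10% of the substrate charged, yet the new flask is asked about at 12 min.

- autumn: left-handed substrate 0.15 M; right-handed substrate 0.15 M; partner 2 equiv; precatalyst 0.5 mol%; run made earlier
- flask: left-handed substrate 0.10 M; partner 2.00 equiv; precatalyst 0.5 mol%; right-handed substrate 0.10 M; time 12 min

- autumn (time / s: left-handed product / %, right-handed product / %, left-handed substrate / %): 10.0: 0.7, 0, 49.4; 20.0: 0, 1.6, 49.7; 30.0: 0, 1.2, 49.2; 40.0: 0.8, 0.3, 49.6; 50.0: 1.0, 3.4, 48.1; 60.0: 1.3, 4.2, 48.7; 80.0: 2.4, 6.7, 48.0

(readings scatter by 0.5 percentage points)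

- excess of left-handed product over right-handed product in the product at 15 s
- excess of left-handed product over right-handed product in the product at 12 min
- part of the left-handed substrate and right-handed substrate charged together that has reacted at 12 min

- free catalyst is single-handed; left-handed substrate and right-handed substrate are mirror images of each other, charged as a racemate, each of them at the stated concentration
- an excess is the difference of the two amounts in percent of their sum
- an excess is below zero if the other one leads
- no earlier run changes the charge of precatalyst; that part of a forecast is a guess

So I look for something in these early readings that survives a change of clock. Suppose each substrate is lost at a rate first order in itself, and both meet the same catalyst and the same partner. Then however those two change with time, they cancel when I divide one fractional rate by the other. While the substrates stand nearly equal, that quotient is simply right-handed product over left-handed product. The early readings sit close to their scatter, so I sum all 7 of each: 17.4% over 6.20%, which gives 2.81. This number s, the fractional rate of loss of right-handed substrate divided by that of left-handed substrate, is the selectivity factor. It is a loose reading, since the left-handed sum is good to about 1.3 percentage points.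

At the early end, the excess is (1 − s)/(1 + s), so I expect −47.5% at 15 s. Integrating the quotient joins this to the late end without any time in it: [right-handed substrate] over its charge equals [left-handed substrate] over its charge, raised to the power s. If a fraction 0.5 of the left-handed substrate remains, then 14.3% of the right-handed remains, the conversion is 67.8% and the excess is −26.3%. Where the flask stands on this curve at 12 min is my guess, and I put it near that point.

The forecast, whose late numbers differ from my point on the curve, gives an excess of −48% (−75% to −20%) at 15 s, and at 12 min an excess of −25% (−40% to −10%) with 70% (42% to 92%) reacted, in its words: “The product excess stays roughly constant”.

The flask gives an excess of −52.4% at 15 s, and at 12 min an excess of −35.2% with 59.1% reacted.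

    partner + precatalyst → free catalyst + spent reagent (k = 0.0140 /M/s)
    free catalyst + left-handed substrate ⇌ catalyst intermediate A (K = 3.80 /M, k = 4700 /M/s)
    partner + catalyst intermediate A → free catalyst + left-handed product (k = 31.0 /M/s)
    free catalyst → spent catalyst (k = 0.00820 /s)
    free catalyst + right-handed substrate ⇌ catalyst intermediate B (K = 38.0 /M, k = 780 /M/s)
    partner + catalyst intermediate B → free catalyst + right-handed product (k = 11.0 /M/s)

At 12.0 min the flask still holds, unbound, 62% of the left-handed substrate charged and 20% of the right-handed substrate charged, the right-handed being the less. The power rule with the autumn s gives 26.1% for the right-handed, and read backwards the pair gives s = 3.33. A neighbouring flask, the same but with 0.85 mol% of precatalyst, runs further by 12 min, to 69.5% reacted and an excess of −29.1%. Unbound, it holds 51% of its left-handed substrate and 10% of its right-handed substrate, where the autumn s gives 14.9% for the right-handed, and its pair reads back as s = 3.35.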